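The constants come from no measurement; what happens was integrated by code.

The vessel holds substrate in one phase and its reagent in another, so reagent must cross before it can react.

    reagent in the reaction phase ⇌ reagent in the second phase, rate k1*([reagent in the reaction phase] - [reagent in the second phase]/K1) per volume of the first phase (K1 = 19, k1 = 0.057 /s)
    substrate + reagent in the reaction phase → target (k2 = 1.4 /M/s)
    target ⇌ product in the second phase, rate k3*([target] - [product in the second phase]/K3) per volume of the first phase (K3 = 1.4, k3 = 0.35 /s)
    target → decomposed product (k4 = 0.096 /s)
    substrate ⇌ dormant form (K5 = 2.0, k5 = 0.11 /s)
    reagent in the reaction phase → decomposed reagent (k6 = 0.012 /s)
    2 substrate → self-condensation product (k7 = 0.12 /M/s)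

substrate 0.35 M; reagent in the second phase 4.00 equiv; time 20 s; volume of the second phase over the first 0.50

* how much target and product in the second phase together there is at 20 s, in percent of the substrate charged
* part of the substrate charged that has reacted at 20 s

- percent here means substrate units held: one self-condensation product counts as two
- what is said of target includes product in the second phase
- a doubled species enters its step squared and goes two at a time
- in the second phase: reagent in the second phase, product in the second phase; everything else is in the first
- charges count per volume of the first phase; a concentration in a rate is the amount of a species over the volume of its own phase; every rate counts per litre of the first phase
- what has gone from substrate into another species counts as reacted, even if it can come back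
- run time (flask): 20 s

Two chemists at this vessel disagree about the reagent in the reaction phase. The first says it stands at its partition level, 42.1% of the substrate charge. Substrate then turns over by a pseudo-first-order step at 0.206 /s. Competing with condensation at its starting pace, that gives 23.0% target after decay, with 98.4% of the substrate reacted.

The second, whose side I take, freezes the reagent in the second phase: one full turnover of substrate costs a quarter of that stock. Reagent then crosses at a steady rate, the leak 0.0240 /s, meaning the reagent entering the reaction phase each second, as a fraction of the substrate charge, while the stock stands at its charge. The leak is slower than the first chemist's turnover at full substrate.

My reckoning needs free substrate. Dormant form equilibrates quickly, with a relaxation half-life of 4.20 s, shorter than the run, and holds back all but a third of the pool. Condensation, charged against the undiluted pool, leaves 12.4% free at the end, so 87.6% has reacted. At that level, substrate catches 46.9% of the leak; the rest crosses back or decomposes. Target decays at 0.0565 /s once its second-phase part is counted as protected, which gives a survival window of 12.0 s. Leak times share times window is 13.5%.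

The forecast, 14.5% and 88%, stands on the same side, “Reagent leaks slowly out of the second phase”, and its yield is a little above mine.

This flask gives 12.0% and 86.0%, a yield nearer the leak view than the partition view. At 20.0 s the stock is 91.0% of its charge, and reaction-phase reagent is 13.4% of the substrate charge against a partition level of 38.3%. The partition view belongs to the late flask: at 200 s, with substrate at 0.158%, those figures are 22.6% and 27.4%. The neighbour flask with 0.087 M of substrate keeps the same leak, since its equivalents are held. Its free substrate reckons to 23.5% and its share to 29.3%, so I get 8.44% target and 76.5% reacted; that flask gives 6.55% and 74.4%.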